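**Assumption:** (2Z,6E)-farnesol is not counted as a cheap catalogue compound, so it is made in step 1; of the two antipodes of the Schiff-base ligand in step 2, the one that delivers the (2R,3R) bromochloride is used (the sense of induction is not predicted here).

Positions follow farnesane/bisabolane numbering: C1 is the carbinol carbon of farnesol, the ring is C1–C6, C14 sits on C7 and C15 on C3.

## Retrosynthetic overview

1. The target comes from a (10R)-10,11-epoxide by epoxide-to-allylic-alcohol isomerisation; the epoxide comes from Shi epoxidation of the prenyl terminus (C10 is set last).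
2. The C6 carbinol with its C7=C14 methylene comes from a singlet-oxygen ene reaction on the tetrasubstituted C6=C7 alkene of a bromochlorinated γ-bisabolene, as in the presumed biosynthesis; O2 enters anti to the axial bromine.
3. The ring comes from the farnesyl-to-bisabolyl cation–olefin closure of C1 onto C6=C7, run on an acyclic chain that already carries C2–Br and C3–Cl (primary triflate → bromiranium ion → bisabolyl cation → alkene).
4. The acyclic bromochloride comes from catalytic enantioselective bromochlorination of (2Z,6E)-farnesol (sets C2 and C3), itself from prenol dianion and geranyl bromide.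
5. Ring order: there is one carbocycle only, formed in step 3.

## Route

Step 1
Reactants: 1 prenol (3-methylbut-2-en-1-ol); 2 geranyl bromide, (2E)-1-bromo-3,7-dimethylocta-2,6-diene
Product: 4 (2Z,6E)-farnesol, via prenol dianion 3 (not isolated)
Conditions: n-BuLi (2.2 equiv), TMEDA, Et2O, 0 °C → rt; then 2, −78 °C → rt; H2O
Reagents that add atoms: none
Why: Alkoxide-directed allylic lithiation removes a proton from the methyl group cis to CH2OLi, and the chelated Z-allyllithium is alkylated at its CH2 terminus by the primary allylic bromide (SN2, prenol-dianion alkylation), which fixes the 2Z geometry needed for a trans Br/Cl pair on the later ring and carries over the 6E alkene of 2; no stereocentre is formed.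

Step 2
Reactants: 4 (2Z,6E)-farnesol
Product: 5 (2R,3R,6E)-2-bromo-3-chloro-3,7,11-trimethyldodeca-6,10-dien-1-ol
Conditions: NBS (1.1 equiv), ClTi(OiPr)3 (1.1 equiv), chiral tridentate Schiff-base (salicylaldimine of an amino alcohol) ligand (20 mol %), hexanes, −20 °C
Reagents that add atoms: N-bromosuccinimide, O=C1CCC(=O)N1Br; chlorotitanium triisopropoxide ClTi(OiPr)3, CC(C)O[Ti](Cl)(OC(C)C)OC(C)C
Why: Titanium-mediated catalytic enantioselective bromochlorination of an allylic alcohol (Burns type): the tetravalent titanium alkoxide of 4, bound to the chiral Schiff base, steers Br+ from NBS onto one face of the C2=C3 alkene and delivers chloride anti to the tertiary C3 (Markovnikov), so anti addition across the Z-alkene gives the (2R,3R) pair in one step while the two remote alkenes, which cannot bind titanium, stay intact.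

Step 3
Reactants: 5 (2R,3R,6E)-2-bromo-3-chloro-3,7,11-trimethyldodeca-6,10-dien-1-ol
Product: 9 (1R,2R)-2-bromo-1-chloro-1-methyl-4-(6-methylhept-5-en-2-ylidene)cyclohexane, via primary triflate 6 (not isolated), via bromiranium triflate 7 (not isolated), via bisabolyl cation 8 (not isolated)
Conditions: Tf2O (1.05 equiv), 2,6-di-tert-butyl-4-methylpyridine (2.5 equiv), CH2Cl2, −78 °C; then (CF3)2CHOH (dilute to 0.005 M), −40 → 0 °C
Reagents that add atoms: none
Why: Proposed new method: the β-bromo triflate ionises with anchimeric help from bromine to a C1–C2 bromiranium ion, the C6=C7 alkene attacks the primary C1 (the C2 terminus is neopentyl-like and deactivated by the C3 chlorine) just as C1 of the farnesyl cation is attacked on the way to the bisabolyl cation, and the tertiary C7 cation loses the C6 proton (E1, Zaitsev) to give the tetrasubstituted alkylidene as an E/Z mixture, with C2 and C3 unchanged because no bond to them is broken; the closest known reactions are the solvolytic generation of bromiranium ions from β-bromo sulfonates in (CF3)2CHOH, pi-route cyclisations of alkenyl sulfonates and bromiranium-initiated polyene cyclisations.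

Step 4
Reactants: 9 (1R,2R)-2-bromo-1-chloro-1-methyl-4-(6-methylhept-5-en-2-ylidene)cyclohexane
Product: 11 (1S,3R,4R)-3-bromo-4-chloro-4-methyl-1-(6-methylhepta-1,5-dien-2-yl)cyclohexan-1-ol, via allylic hydroperoxide 10 (not isolated)
Conditions: O2, hν (white LED), tetraphenylporphyrin (cat.), CH2Cl2, −20 °C, stopped at about 1 equiv uptake; then PPh3, −20 °C → rt
Reagents that add atoms: oxygen (O2), O=O
Why: Schenck ene reaction of singlet oxygen: the tetrasubstituted C6=C7 alkene reacts far faster than the trisubstituted C10=C11 alkene, the ring hydrogens of an alkylidenecyclohexane are poorly aligned so oxygen ends on C6 with hydrogen taken from the C14 methyl, and O2 comes to the face of C6 opposite the axial C2 bromine (trans-diaxial Br/Cl chair), which sets C6 as S (OH cis to Cl, trans to Br); PPh3 then reduces the hydroperoxide without touching C6.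

Step 5
Reactants: 11 (1S,3R,4R)-3-bromo-4-chloro-4-methyl-1-(6-methylhepta-1,5-dien-2-yl)cyclohexan-1-ol
Product: 12 (1S,3R,4R)-3-bromo-4-chloro-1-{4-[(2R)-3,3-dimethyloxiran-2-yl]but-1-en-2-yl}-4-methylcyclohexan-1-ol
Conditions: D-fructose-derived Shi ketone (30 mol %), KHSO5 (as 2KHSO5·KHSO4·K2SO4), K2CO3, Bu4NHSO4, MeCN/CH2(OMe)2/aq. buffer pH 10.5, 0 °C
Reagents that add atoms: potassium peroxymonosulfate KHSO5, [K+].[O-]S(=O)(=O)OO
Why: Shi asymmetric epoxidation: the chiral dioxirane epoxidises the electron-rich trisubstituted C10=C11 alkene and leaves the hindered 1,1-disubstituted alkene next to the tertiary carbinol alone, and the D-fructose-derived ketone delivers oxygen through its spiro transition state to give the (10R) epoxide under reagent control, the ring centres being too remote to interfere.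

Step 6
Reactants: 12 (1S,3R,4R)-3-bromo-4-chloro-1-{4-[(2R)-3,3-dimethyloxiran-2-yl]but-1-en-2-yl}-4-methylcyclohexan-1-ol
Product: 13 (1S,3R,4R)-3-bromo-4-chloro-1-[(5R)-5-hydroxy-6-methylhepta-1,6-dien-2-yl]-4-methylcyclohexan-1-ol
Conditions: Et2Al(TMP) (4 equiv, from lithium 2,2,6,6-tetramethylpiperidide and Et2AlCl), PhMe, 0 °C; then aq. NH4Cl
Reagents that add atoms: none
Why: Aluminium amide epoxide-to-allylic-alcohol rearrangement (Yamamoto–Nozaki type): aluminium binds the epoxide oxygen and the amide removes a syn proton from a methyl group, so the C11–O bond breaks and the C10–O bond, with its R configuration, is untouched; the first equivalent only forms the aluminium alkoxide of the tertiary alcohol, and the ring halides, equatorial in the favoured chair, have no anti-periplanar hydrogen for E2.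

## Compound list

1 | prenol, 3-methylbut-2-en-1-ol | CC(C)=CCO | starting material
2 | geranyl bromide, (2E)-1-bromo-3,7-dimethylocta-2,6-diene | CC(C)=CCC/C(C)=C/CBr | starting material
3 | prenol dianion, dilithiated at oxygen and at the methyl carbon cis to CH2O | [Li]OC/C=C(/C)C[Li] | intermediate (not isolated)
4 | (2Z,6E)-farnesol, (2Z,6E)-3,7,11-trimethyldodeca-2,6,10-trien-1-ol | CC(C)=CCC/C(C)=C/CC/C(C)=C\CO | intermediate
5 | (2R,3R,6E)-2-bromo-3-chloro-3,7,11-trimethyldodeca-6,10-dien-1-ol | CC(C)=CCC/C(C)=C/CC[C@@](C)(Cl)[C@H](Br)CO | intermediate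
6 | (2R,3R,6E)-2-bromo-3-chloro-3,7,11-trimethyldodeca-6,10-dien-1-yl trifluoromethanesulfonate | CC(C)=CCC/C(C)=C/CC[C@@](C)(Cl)[C@H](Br)COS(=O)(=O)C(F)(F)F | intermediate (not isolated)
7 | bromiranium triflate: Br+ bridges C1 and C2 of the chain of 6, C2 and C3 arranged as in 5 | CC(C)=CCC/C(C)=C/CC[C@@](C)(Cl)[C@H]1C[Br+]1.[O-]S(=O)(=O)C(F)(F)F | intermediate (not isolated)
8 | bisabolyl-type cation: 2-[(3R,4R)-3-bromo-4-chloro-4-methylcyclohexyl]-6-methylhept-5-en-2-ylium triflate (C1 of the ring either way) | CC(C)=CCC[C+](C)C1CC[C@@](C)(Cl)[C@H](Br)C1.[O-]S(=O)(=O)C(F)(F)F | intermediate (not isolated)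
9 | (1R,2R)-2-bromo-1-chloro-1-methyl-4-(6-methylhept-5-en-2-ylidene)cyclohexane, E/Z mixture at the exocyclic alkene | CC(C)=CCCC(C)=C1CC[C@@](C)(Cl)[C@H](Br)C1 | intermediate
10 | (1S,3R,4R)-3-bromo-4-chloro-4-methyl-1-(6-methylhepta-1,5-dien-2-yl)cyclohexyl hydroperoxide | C=C(CCC=C(C)C)[C@]1(OO)CC[C@@](C)(Cl)[C@H](Br)C1 | intermediate (not isolated)
11 | (1S,3R,4R)-3-bromo-4-chloro-4-methyl-1-(6-methylhepta-1,5-dien-2-yl)cyclohexan-1-ol | C=C(CCC=C(C)C)[C@]1(O)CC[C@@](C)(Cl)[C@H](Br)C1 | intermediate
12 | (1S,3R,4R)-3-bromo-4-chloro-1-{4-[(2R)-3,3-dimethyloxiran-2-yl]but-1-en-2-yl}-4-methylcyclohexan-1-ol | C=C(CC[C@H]1OC1(C)C)[C@]2(O)CC[C@@](C)(Cl)[C@H](Br)C2 | intermediate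
13 | (1S,3R,4R)-3-bromo-4-chloro-1-[(5R)-5-hydroxy-6-methylhepta-1,6-dien-2-yl]-4-methylcyclohexan-1-ol | C=C(C)[C@H](O)CCC(=C)[C@]1(O)CC[C@@](C)(Cl)[C@H](Br)C1 | target

## Step count and risks

Total: 6 steps. Longest linear sequence: 6 steps (1 and 2 to 13).

**Step 3, the ring closure.** Two things can go wrong. The bromiranium ion 7 may hand Br+ to one of the trisubstituted alkenes instead of being alkylated at C1; high dilution and low temperature are meant to hold this down. More likely, cation 8 loses a proton from C14 or C8 as well as from C6, so 9 comes with its double-bond isomers. The fallback sets out from 5 and comes back at 9. The same ionisation is run, and the exocyclic-methylene isomer (1R,2R)-2-bromo-1-chloro-1-methyl-4-(6-methylhepta-1,5-dien-2-yl)cyclohexane F1, formed beside 9, is not discarded. The mixture is treated with chloro[N,N'-bis(3,5-di-tert-butylsalicylidene)ethane-1,2-diaminato]cobalt (a trivalent cobalt complex, 5 mol %) and catalytic PhSiH3 in benzene at rt. In this radical hydrogen-atom-transfer isomerisation H• adds to the CH2 terminus of F1, the tertiary C7 radical gives up the C6 hydrogen, and the tetrasubstituted alkene 9, which no longer accepts H•, accumulates. The trisubstituted C10=C11 alkene and the alkyl halides are expected to be spared; the C7=C8 isomer is not converted and is removed on AgNO3-impregnated silica.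

**Step 4, the ene reaction.** Singlet oxygen may take hydrogen from the C8 methylene as well as from the C14 methyl, giving C7=C8 isomers of 11, and over-oxidation at C10=C11 is possible. The fallback sets out from 9 and comes back at 11. mCPBA (1.0 equiv, NaHCO3, CH2Cl2, −40 °C) epoxidises the tetrasubstituted alkene first, from the face away from the axial bromine, to give the spiro-epoxide (3S,5R,6R)-5-bromo-6-chloro-2,6-dimethyl-2-(4-methylpent-3-en-1-yl)-1-oxaspiro[2.5]octane F2. Et2Al(TMP) in PhMe at 0 °C then removes a proton from the methyl group on the epoxide carbon (CH3 is preferred over chain CH2 and ring CH2) and opens the C7–O bond, which gives 11 with the oxygen left on C6.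

**Step 6, the epoxide isomerisation.** The aluminium amide may cause loss of HBr or HCl, or a Grob-type fragmentation of the C6 alkoxide with the C2 bromide. The fallback sets out from 12 and comes back at 13. TMSOTf (3 equiv) and 2,6-lutidine in PhMe at −78 → −40 °C first silylate the tertiary alcohol, then open the epoxide at the tertiary C11 with loss of a methyl proton. This gives the bis(trimethylsilyl) ether of 13, F3, with C10–O intact; citric acid in MeOH at 0 °C then removes both silyl groups to give 13.

## Further compounds

F1 | step 3 | (1R,2R)-2-bromo-1-chloro-1-methyl-4-(6-methylhepta-1,5-dien-2-yl)cyclohexane, both C4 epimers | C=C(CCC=C(C)C)C1CC[C@@](C)(Cl)[C@H](Br)C1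
F2 | step 4 | (3S,5R,6R)-5-bromo-6-chloro-2,6-dimethyl-2-(4-methylpent-3-en-1-yl)-1-oxaspiro[2.5]octane, both C2 epimers | CC(C)=CCCC1(C)O[C@]12CC[C@@](C)(Cl)[C@H](Br)C2
F3 | step 6 | bis(trimethylsilyl) ether of 13, {[(1S,3R,4R)-3-bromo-4-chloro-4-methyl-1-{(5R)-6-methyl-5-[(trimethylsilyl)oxy]hepta-1,6-dien-2-yl}cyclohexyl]oxy}trimethylsilane | C=C(C)[C@H](O[Si](C)(C)C)CCC(=C)[C@]1(O[Si](C)(C)C)CC[C@@](C)(Cl)[C@H](Br)C1
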